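**Retrosynthetic overview**
- Final C=C bond: boron-templated (Pabon) aldol condensation of a terpenyl vanillin-ether aldehyde with feruloylacetone; both arenes come from catechol via vanillin.
- Allyl aryl ether C–O bond: Pd-catalysed, stereoretentive allylic etherification of a cis-4-hydroxy allylic carbonate with a vanillin acetal phenol.
- Side chain: B-alkyl Suzuki coupling of the C7 vinyl group with 1-bromo-2-methylpropene. The C6–C7 bond and both of its stereocentres come from an Ir-catalysed branched allylation of a cyclohexenone α′-enolate with crotyl carbonate (new step).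
- Rings: none is constructed. The cyclohexene is 2-methylcyclohex-2-enone, functionalised in the order C4–O (CBS), C1=O (Rh C–H oxidation), C6/C7 (Ir), C1–OH (Luche), C4–OAr (Pd).

Assumption: the target is drawn as the enol tautomer of the β-diketone; catalyst antipodes ((R)-CBS, (Ra,R,R)-phosphoramidite) are assigned from the standard selectivity models and would be swapped if a model reaction showed the opposite sense.

Ring numbering in the "Why" lines follows the target cyclohexenol (C1 = CHOH, C3 = CMe, C4 = CH–OAr, C6 = CH–side chain, C7 = side-chain CH).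

**Route**

Step 1
Reactants: 1, 2-methylcyclohex-2-en-1-one
Product: 2, (S)-2-methylcyclohex-2-en-1-ol
Conditions: (R)-Me-CBS (10 mol%), catecholborane, toluene, −78 °C
Reagents that add atoms: none
Why: CBS reduction; the oxazaborolidine binds the ketone anti to the larger 2-methylvinyl arm and delivers hydride to one face, setting the carbinol centre (future C4, S).

Step 2
Reactants: 2, (S)-2-methylcyclohex-2-en-1-ol
Product: 3, (S)-tert-butyldimethyl[(2-methylcyclohex-2-en-1-yl)oxy]silane
Conditions: TBSCl, imidazole, DMF, rt
Reagents that add atoms: TBSCl, CC(C)(C)[Si](C)(C)Cl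
Why: standard silylation; a silyl ether is a poor leaving group, which is needed at the later dienolate stage.

Step 3
Reactants: 3
Product: 4, (S)-4-[(tert-butyldimethylsilyl)oxy]-3-methylcyclohex-2-en-1-one
Conditions: Rh2(cap)4 (1 mol%), t-BuOOH (70% aq, 5 equiv), K2CO3, CH2Cl2, rt
Reagents that add atoms: tert-butyl hydroperoxide, CC(C)(C)OO (ketone oxygen)
Why: Rh-catalysed allylic C–H oxidation (H-abstraction/peroxidation) occurs at the ring CH2 next to the unsubstituted alkene carbon, the same site preference that turns 1-methylcyclohexene into 3-methylcyclohexenone; the silyloxy stereocentre is untouched.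

Step 4
Reactants: 5, (E)-but-2-en-1-ol
Product: 6, (E)-but-2-en-1-yl methyl carbonate
Conditions: ClCO2Me, pyridine, CH2Cl2, 0 °C
Reagents that add atoms: methyl chloroformate, COC(=O)Cl
Why: routine acylation of a primary allylic alcohol to the allyl electrophile.

Step 5
Reactants: 4; 6, (E)-but-2-en-1-yl methyl carbonate
Product: 7, (4S,6R)-6-[(2S)-but-3-en-2-yl]-4-[(tert-butyldimethylsilyl)oxy]-3-methylcyclohex-2-en-1-one
Conditions: LiHMDS, THF, −78 °C; ZnCl2 (0.55 equiv), to 0 °C; then [Ir(cod)Cl]2 (2 mol%), (Ra,R,R)-Feringa phosphoramidite (4 mol%, pre-activated with n-PrNH2), 6 (1.3 equiv), THF, 0 °C → rt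
Reagents that add atoms: none (the C4 unit comes from 6)
Why: Proposed new method: Ir-catalysed branched allylation of a cross-conjugated α′-zinc dienolate with a crotyl carbonate; the cyclometalated Ir(I)–phosphoramidite ionises 6 with inversion to an (η3-crotyl)Ir(III) species that is attacked outer-sphere at its substituted terminus, so the catalyst fixes the allyl face (C7 = S) and the branched regiochemistry, while the enolate face is fixed by the pseudoaxial C4–OTBS (A1,2 strain with the C3 methyl), the bulky allyl–Ir approaching anti to it (4,6-trans, C6 = R); the closest known reaction type is the Ir/phosphoramidite allylic alkylation of silyl enol ethers or metal enolates of simple ketones with aryl-substituted allyl carbonates, not yet shown for an α′-dienolate/crotyl pair setting two adjacent stereocentres.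

Step 6
Reactants: 7
Product: 8, (4S,6R)-6-[(2S)-but-3-en-2-yl]-4-hydroxy-3-methylcyclohex-2-en-1-one
Conditions: HF·pyridine, THF, 0 °C → rt
Reagents that add atoms: none
Why: acidic desilylation leaves the base-labile C6 centre (α to the ketone) untouched.

Step 7
Reactants: 8
Product: 9, (1S,5R)-5-[(2S)-but-3-en-2-yl]-2-methyl-4-oxocyclohex-2-en-1-yl methyl carbonate
Conditions: ClCO2Me, pyridine, DMAP (cat.), CH2Cl2, 0 °C
Reagents that add atoms: methyl chloroformate, COC(=O)Cl
Why: O-acylation installs the Pd leaving group while C1 is still a ketone, so the two ring oxygens never need to be differentiated.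

Step 8
Reactants: 9
Product: 10, (1S,4R,5R)-5-[(2S)-but-3-en-2-yl]-4-hydroxy-2-methylcyclohex-2-en-1-yl methyl carbonate
Conditions: NaBH4, CeCl3·7H2O, MeOH, −78 °C
Reagents that add atoms: none
Why: Luche 1,2-reduction; axial hydride attack on the half-chair with the C6 substituent equatorial gives the pseudoequatorial alcohol, trans to the side chain and cis to the carbonate (C1 = R).

Step 9
Reactants: 11, catechol
Product: 12, guaiacol (2-methoxyphenol)
Conditions: MeI (1.0 equiv), K2CO3, acetone, reflux
Reagents that add atoms: iodomethane, CI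
Why: Williamson mono-O-methylation; the veratrole by-product is removed by distillation or base extraction.

Step 10
Reactants: 12; 13, glyoxylic acid
Product: 14, 4-hydroxy-3-methoxymandelic acid (racemic)
Conditions: NaOH, H2O, rt
Reagents that add atoms: none
Why: para-selective electrophilic hydroxyalkylation of the phenoxide by the aldehyde.

Step 11
Reactants: 14
Product: 15, vanillin
Conditions: Cu(OH)2 (from CuSO4/NaOH), air, H2O, 95 °C; then H2SO4
Reagents that add atoms: none
Why: oxidative decarboxylation of the mandelic acid to the aryl aldehyde.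

Step 12
Reactants: 15
Product: 16, 4-(1,3-dioxolan-2-yl)-2-methoxyphenol
Conditions: ethylene glycol, p-TsOH (cat.), toluene, reflux (Dean–Stark)
Reagents that add atoms: ethylene glycol, OCCO
Why: acetalisation masks the aldehyde against the later 9-BBN step and leaves the phenol free.

Step 13
Reactants: 15; 17, acetylacetone (3 equiv)
Product: 18, (E)-6-(4-hydroxy-3-methoxyphenyl)hex-5-ene-2,4-dione (feruloylacetone)
Conditions: B2O3, EtOAc, 70 °C; B(On-Bu)3, n-BuNH2; then 0.4 M HCl, 60 °C
Reagents that add atoms: none
Why: Pabon aldol condensation; the boron chelate blocks the central carbon so the terminal methyl condenses, and excess diketone favours mono-condensation.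

Step 14
Reactants: 10; 16
Product: 19, (1R,4S,6R)-6-[(2S)-but-3-en-2-yl]-4-[4-(1,3-dioxolan-2-yl)-2-methoxyphenoxy]-3-methylcyclohex-2-en-1-ol
Conditions: Pd2(dba)3·CHCl3 (2.5 mol%), PPh3 (15 mol%), THF, rt
Reagents that add atoms: none
Why: Tsuji–Trost allylic etherification; Pd ionises the pseudoaxial carbonate with inversion and the phenoxide (formed by the released methoxide) attacks anti to Pd at the terminus distal to the C1 hydroxyl, giving net retention at C4 (S, cis to OH).

Step 15
Reactants: 19; 20, 1-bromo-2-methylprop-1-ene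
Product: 21, 4-{[(1S,4R,5R)-4-hydroxy-2-methyl-5-[(2S)-6-methylhept-5-en-2-yl]cyclohex-2-en-1-yl]oxy}-3-methoxybenzaldehyde
Conditions: 9-BBN (2.5 equiv), THF, 0 °C → rt; then 20 (3 equiv), Pd(dppf)Cl2 (5 mol%), 3 M aq K3PO4, DMF, rt; then 1 M HCl, THF, 0 °C
Reagents that add atoms: water, O (aldehyde oxygen on acetal hydrolysis); 9-BBN adds only H
Why: anti-Markovnikov hydroboration of the only monosubstituted alkene, then B-alkyl Suzuki–Miyaura coupling, completes the 6-methylhept-5-en-2-yl chain without touching C7; the acidic work-up releases the aldehyde.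

Step 16
Reactants: 21; 18
Product: 22, Terpecurcumin B
Conditions: B2O3, EtOAc, 70 °C; B(On-Bu)3, n-BuNH2 (cat.), 70 °C; then 10% aq AcOH, 50 °C
Reagents that add atoms: none
Why: Pabon aldol condensation of the boron-chelated diketone methyl with the aldehyde gives the thermodynamic (E)-enone and, after mild hydrolysis, the enolised curcuminoid; the free alcohol and allyl aryl ether tolerate these conditions.

**Compound list**

1 | 2-methylcyclohex-2-en-1-one | CC1=CCCCC1=O | starting material
2 | (S)-2-methylcyclohex-2-en-1-ol | O[C@H]1CCCC=C1C | intermediate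
3 | (S)-tert-butyldimethyl[(2-methylcyclohex-2-en-1-yl)oxy]silane | CC(C)(C)[Si](C)(C)O[C@H]1CCCC=C1C | intermediate
4 | (S)-4-[(tert-butyldimethylsilyl)oxy]-3-methylcyclohex-2-en-1-one | CC(C)(C)[Si](C)(C)O[C@H]1CCC(=O)C=C1C | intermediate
5 | (E)-but-2-en-1-ol | C/C=C/CO | starting material
6 | (E)-but-2-en-1-yl methyl carbonate | C/C=C/COC(=O)OC | intermediate
7 | (4S,6R)-6-[(2S)-but-3-en-2-yl]-4-[(tert-butyldimethylsilyl)oxy]-3-methylcyclohex-2-en-1-one | CC(C)(C)[Si](C)(C)O[C@H]1C[C@H]([C@@H](C)C=C)C(=O)C=C1C | intermediate
8 | (4S,6R)-6-[(2S)-but-3-en-2-yl]-4-hydroxy-3-methylcyclohex-2-en-1-one | O[C@H]1C[C@H]([C@@H](C)C=C)C(=O)C=C1C | intermediate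
9 | (1S,5R)-5-[(2S)-but-3-en-2-yl]-2-methyl-4-oxocyclohex-2-en-1-yl methyl carbonate | COC(=O)O[C@H]1C[C@H]([C@@H](C)C=C)C(=O)C=C1C | intermediate
10 | (1S,4R,5R)-5-[(2S)-but-3-en-2-yl]-4-hydroxy-2-methylcyclohex-2-en-1-yl methyl carbonate | COC(=O)O[C@H]1C[C@H]([C@@H](C)C=C)[C@@H](O)C=C1C | intermediate
11 | catechol | Oc1ccccc1O | starting material
12 | guaiacol | COc1ccccc1O | intermediate
13 | glyoxylic acid | O=CC(=O)O | starting material
14 | 4-hydroxy-3-methoxymandelic acid (racemic) | COc1cc(C(O)C(=O)O)ccc1O | intermediate
15 | vanillin | COc1cc(C=O)ccc1O | intermediate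
16 | 4-(1,3-dioxolan-2-yl)-2-methoxyphenol | COc1cc(C2OCCO2)ccc1O | intermediate
17 | acetylacetone | CC(=O)CC(C)=O | starting material
18 | (E)-6-(4-hydroxy-3-methoxyphenyl)hex-5-ene-2,4-dione | CC(=O)CC(=O)/C=C/c1ccc(O)c(OC)c1 | intermediate
19 | (1R,4S,6R)-6-[(2S)-but-3-en-2-yl]-4-[4-(1,3-dioxolan-2-yl)-2-methoxyphenoxy]-3-methylcyclohex-2-en-1-ol | COc1cc(C2OCCO2)ccc1O[C@H]3C[C@H]([C@@H](C)C=C)[C@@H](O)C=C3C | intermediate
20 | 1-bromo-2-methylprop-1-ene | CC(C)=CBr | starting material
21 | 4-{[(1S,4R,5R)-4-hydroxy-2-methyl-5-[(2S)-6-methylhept-5-en-2-yl]cyclohex-2-en-1-yl]oxy}-3-methoxybenzaldehyde | COc1cc(C=O)ccc1O[C@H]2C[C@H]([C@@H](C)CCC=C(C)C)[C@@H](O)C=C2C | intermediate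
22 | Terpecurcumin B | COc1cc(/C=C/C(=O)/C=C(O)/C=C/c2ccc(O[C@H]3C[C@H]([C@@H](C)CCC=C(C)C)[C@@H](O)C=C3C)c(OC)c2)ccc1O | target

**Totals**
- Total steps: 16.
- Longest linear sequence: 10 steps (1 → 2 → 3 → 5 → 6 → 7 → 8 → 14 → 15 → 16, from 2-methylcyclohex-2-en-1-one).

**Three steps most likely to fail**
- **Step 5 (proposed new Ir allylation).** Risks are linear crotylation, a mismatch between catalyst and substrate control at C6, and over-allylation.
- **Step 3 (allylic C–H oxidation).** Risks are abstraction of the α-silyloxy C–H and modest yield. Fallback: take the C1 oxygen from a phenol instead of a C–H bond. Oxidise o-cresol (PhI(OAc)2, MeOH) to 4,4-dimethoxy-2-methylcyclohexa-2,5-dienone, hydrogenate the disubstituted alkene (RhCl(PPh3)3, H2), then CBS reduction, TBS protection and ketal hydrolysis give 4.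
- **Step 14 (Pd etherification).** Risks are attack at C2 and β-hydride elimination to a diene or arene. Fallback: make the ether by SNAr with no π-allyl intermediate. Luche-reduce 7, mask C1–OH as a THP ether, remove the TBS group, O-arylate the C4 alkoxide (KHMDS) with 4-fluoro-3-methoxybenzaldehyde (the C4–O bond is untouched, so configuration is retained), then remove the THP group and extend the chain as in step 15 after acetal protection.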